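**Retrosynthetic overview**
- The target is methyl (−)-shikimate carrying three different esters (3-OAc, 4-O-propanoyl, 5-O-(R)-2-methylbutanoyl). Its only ring, the cyclohexene, is made last by one-carbon ring expansion of a cyclopentane.
- C1 (with its CO2Me) is cut out between C2 and C6: a tertiary diazo carbinol, from a 2,3,4-tris(acyloxy)cyclopentanone and methyl diazoacetate, undergoes a vinyl-cation 1,2-shift ended by hydride to give the enoate directly.
- The cyclopentanone comes from a 2,3-diol by O2-acetylation then O3-propanoylation; the diol comes from anti-dihydroxylation of a 4-acyloxycyclopentenone (sets C3 and C4 of the target).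
- The enone ester comes from (R)-4-hydroxycyclopent-2-enone and (R)-2-methylbutanoic acid (both remaining stereocentres bought).
- Ring order: cyclopentane (bought), then cyclohexene (last step).

Assumption: (R)-4-hydroxycyclopent-2-enone, (R)-2-methylbutanoic acid and methyl diazoacetate (as a stabilised solution) are bought as catalogue items.

**Step 1**
Reactants: 1 (4R)-4-hydroxycyclopent-2-en-1-one; 2 (2R)-2-methylbutanoic acid
Product: 3 (4R)-4-{[(2R)-2-methylbutanoyl]oxy}cyclopent-2-en-1-one
Conditions: EDC·HCl (1.2 equiv), DMAP (0.1 equiv), CH2Cl2, 0 °C → rt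
Reagents that add atoms: none
Why: Steglich esterification of a secondary allylic alcohol; the carbinol C–O bond is not broken, so C4 stays R, and catalytic DMAP at or below rt neither epimerises the α-methyl acid nor eliminates the γ-acyloxy enone.

**Step 2**
Reactants: 3 (4R)-4-{[(2R)-2-methylbutanoyl]oxy}cyclopent-2-en-1-one
Product: 4 (2S,3R,4R)-2,3-dihydroxy-4-{[(2R)-2-methylbutanoyl]oxy}cyclopentan-1-one
Conditions: OsO4 (2 mol%), NMO (1.3 equiv), citric acid (1 equiv), t-BuOH/H2O 1:1, rt
Reagents that add atoms: N-methylmorpholine N-oxide C[N+]1([O-])CCOCC1; water O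
Why: Upjohn-type catalytic syn-dihydroxylation in its citric-acid variant for electron-poor alkenes (acidic medium, so no β-elimination or acyl migration); OsO4 adds to the enone face anti to the C4 ester, setting C2 (S) and C3 (R) cis to each other and trans to C4–O.

**Step 3**
Reactants: 4 (2S,3R,4R)-2,3-dihydroxy-4-{[(2R)-2-methylbutanoyl]oxy}cyclopentan-1-one; 5 acetyl chloride
Product: 6 (2S,3S,4R)-2-acetoxy-3-hydroxy-4-{[(2R)-2-methylbutanoyl]oxy}cyclopentan-1-one
Conditions: AcCl (1.05 equiv), 2,4,6-collidine (1.5 equiv), CH2Cl2, −78 → −40 °C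
Reagents that add atoms: none
Why: Kinetic regioselective O-acylation with an acyl chloride and a hindered pyridine at low temperature; the C2–OH next to the ketone is the more acidic hydroxyl, the hydrogen-bond donor of the cis-diol and the less hindered one, so it should react ahead of the C3–OH that lies between two substituted sp3 carbons (no stereocentre is touched).

**Step 4**
Reactants: 6 (2S,3S,4R)-2-acetoxy-3-hydroxy-4-{[(2R)-2-methylbutanoyl]oxy}cyclopentan-1-one; 7 propanoyl chloride
Product: 8 (2S,3S,4R)-2-acetoxy-4-{[(2R)-2-methylbutanoyl]oxy}-3-(propanoyloxy)cyclopentan-1-one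
Conditions: EtCOCl (1.5 equiv), pyridine (3 equiv), DMAP (5 mol%), CH2Cl2, −40 → 0 °C
Reagents that add atoms: none
Why: DMAP-catalysed acyl transfer (Steglich-type acylation) to the only free hydroxyl; the weak base and low temperature keep the cis-acetate from migrating and the β-acyloxy ketone from eliminating.

**Step 5**
Reactants: 8 (2S,3S,4R)-2-acetoxy-4-{[(2R)-2-methylbutanoyl]oxy}-3-(propanoyloxy)cyclopentan-1-one; 9 methyl diazoacetate
Product: 10 methyl 2-[(1S,2S,3S,4R)-2-acetoxy-1-hydroxy-4-{[(2R)-2-methylbutanoyl]oxy}-3-(propanoyloxy)cyclopentyl]-2-diazoacetate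
Conditions: 9 (1.3 equiv), LDA (1.2 equiv), THF, −78 °C; then 8, −78 °C, 20 min; AcOH, −78 °C
Reagents that add atoms: none
Why: Aldol-type addition of lithiated diazoacetate to a ketone (Schöllkopf diazo aldol), fast at −78 °C at the activated α-acyloxy ketone and ahead of enolisation or ester attack; the nucleophile enters anti to the cis C2/C3 acyloxy groups to give mainly the (1S) carbinol, and either C1 epimer serves because C1 becomes sp2 in step 6.

**Step 6**
Reactants: 10 methyl 2-[(1S,2S,3S,4R)-2-acetoxy-1-hydroxy-4-{[(2R)-2-methylbutanoyl]oxy}-3-(propanoyloxy)cyclopentyl]-2-diazoacetate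
Product: 13 methyl (3R,4S,5R)-3-acetoxy-5-{[(2R)-2-methylbutanoyl]oxy}-4-(propanoyloxy)cyclohex-1-ene-1-carboxylate, via alkenyldiazonium ion 11 (not isolated), via cyclohexenyl cation 12 (not isolated)
Conditions: B(C6F5)3 (10 mol%), Et3SiH (4 equiv), CH2Cl2, −40 → 0 °C
Reagents that add atoms: none
Why: Proposed new method: B(C6F5)3 takes the tertiary hydroxide of the β-hydroxy-α-diazo ester to give alkenyldiazonium ion 11; loss of N2 is coupled to a 1,2-shift of the ring CH2 (C5) to the diazonium carbon (the acetoxy-bearing C2 is electron-poor and migrates poorly, and the CH2 lies anti to N2 in the less crowded diazonium geometry), which turns the destabilised exocyclic vinyl cation into the ring-expanded cyclohexenyl cation 12; 12 is reduced at C2 by hydride from Et3SiH, and Et3Si+ strips hydroxide from boron so the Lewis acid turns over (net 10 + 2 Et3SiH → 13 + N2 + (Et3Si)2O + H2); the closest known reaction type is the Lewis-acid vinyl-cation ring expansion of cycloalkanone-derived β-hydroxy-α-diazo carbonyl compounds (so far ended by C–H insertion, arene or heteroatom capture) combined with silane hydride transfer to carbocations (ionic hydrogenation, B(C6F5)3/silane deoxygenation); no stereocentre is made and C3, C4 and C5 are not touched.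

**Compound list**
1 | (4R)-4-hydroxycyclopent-2-en-1-one | O=C1C[C@@H](O)C=C1 | starting material
2 | (2R)-2-methylbutanoic acid | CC[C@@H](C)C(=O)O | starting material
3 | (4R)-4-{[(2R)-2-methylbutanoyl]oxy}cyclopent-2-en-1-one | O=C1C[C@@H](OC(=O)[C@H](C)CC)C=C1 | intermediate
4 | (2S,3R,4R)-2,3-dihydroxy-4-{[(2R)-2-methylbutanoyl]oxy}cyclopentan-1-one (the two OH cis to each other and trans to the C4 ester) | O[C@@H]1[C@H](O)C(=O)C[C@H]1OC(=O)[C@H](C)CC | intermediate
5 | acetyl chloride | CC(=O)Cl | starting material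
6 | (2S,3S,4R)-2-acetoxy-3-hydroxy-4-{[(2R)-2-methylbutanoyl]oxy}cyclopentan-1-one | O[C@@H]1[C@H](OC(C)=O)C(=O)C[C@H]1OC(=O)[C@H](C)CC | intermediate
7 | propanoyl chloride | CCC(=O)Cl | starting material
8 | (2S,3S,4R)-2-acetoxy-4-{[(2R)-2-methylbutanoyl]oxy}-3-(propanoyloxy)cyclopentan-1-one | CCC(=O)O[C@@H]1[C@H](OC(C)=O)C(=O)C[C@H]1OC(=O)[C@H](C)CC | intermediate
9 | methyl diazoacetate | COC(=O)C=[N+]=[N-] | starting material
10 | methyl 2-[(1S,2S,3S,4R)-2-acetoxy-1-hydroxy-4-{[(2R)-2-methylbutanoyl]oxy}-3-(propanoyloxy)cyclopentyl]-2-diazoacetate (major C1 epimer, OH cis to the C2 acetate) | CCC(=O)O[C@@H]1[C@H](OC(C)=O)[C@@](O)(C(=[N+]=[N-])C(=O)OC)C[C@H]1OC(=O)[C@H](C)CC | intermediate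
11 | [(2R,3S,4R)-2-acetoxy-4-{[(2R)-2-methylbutanoyl]oxy}-3-(propanoyloxy)cyclopentylidene](methoxycarbonyl)methanediazonium ion (from 10 by loss of hydroxide) | CCC(=O)O[C@@H]1[C@H](OC(C)=O)C(=C([N+]#N)C(=O)OC)C[C@H]1OC(=O)[C@H](C)CC | intermediate
12 | (3R,4S,5R)-3-acetoxy-1-(methoxycarbonyl)-5-{[(2R)-2-methylbutanoyl]oxy}-4-(propanoyloxy)cyclohex-1-en-2-yl cation (the target skeleton lacking H-2) | CCC(=O)O[C@@H]1[C@H](OC(C)=O)[C+]=C(C(=O)OC)C[C@H]1OC(=O)[C@H](C)CC | intermediate
13 | methyl (3R,4S,5R)-3-acetoxy-5-{[(2R)-2-methylbutanoyl]oxy}-4-(propanoyloxy)cyclohex-1-ene-1-carboxylate | CCC(=O)O[C@@H]1[C@H](OC(C)=O)C=C(C(=O)OC)C[C@H]1OC(=O)[C@H](C)CC | target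

**Totals**
Total step count: 6. Longest linear sequence: 6 steps (1 → 3 → 4 → 6 → 8 → 10 → 13).

**Three steps most likely to fail**

Step 3 (regioselective acetylation of the diol). The bias towards the α-ketol hydroxyl may be modest, the acetate can migrate between the cis oxygens, and the regioisomers would be nearly inseparable once both positions are acylated. The fallback replaces selective acylation by selective de-acylation; it sets out from 4 and returns at 8, so it also replaces step 4. Diol 4 is acylated twice with 7 (EtCOCl, pyridine, cat. DMAP, CH2Cl2, −20 °C) to give the 2,3-dipropanoate F1. Lipase-catalysed butanolysis under neutral conditions (CAL-B, n-BuOH, MTBE, 30 °C) should remove the activated, less hindered ester on the α-ketol oxygen to give the 2-hydroxy 3-propanoate F2. Acetylation of F2 with 5 (AcCl, pyridine, CH2Cl2, −40 °C) gives 8.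

Step 5 (diazo aldol on a base-sensitive ketone). Lithiated diazoacetate may enolise 8, which would lead to β-elimination of an acyloxy group or epimerisation at C2, and the lithium alkoxide may take the neighbouring acetate. The fallback avoids a stoichiometric strong base; it sets out from 9 and 8 and returns at 10. Compound 9 is C-silylated (TMSOTf, iPr2NEt, Et2O, −78 °C) to methyl 2-diazo-2-(trimethylsilyl)acetate F3. F3 adds to 8 under catalytic fluoride (TBAT 5 mol%, THF, −40 °C; desilylative aldol in which the new alkoxide is silylated as it forms) to give the O-trimethylsilyl ether of 10 F4. HF·pyridine in THF at 0 °C frees 10.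

Step 6 (the new reductive ring expansion; the riskiest step). Cation 12 may be captured by the neighbouring acetate or by returning hydroxide (which gives the β-keto ester) before hydride arrives, the acetoxy-bearing carbon may migrate instead of the CH2, a hydridoborate may reduce 11 at carbon before N2 is lost, or the enoate may be hydrosilylated. The fallback uses known chemistry only; it sets out from 10 and returns at 13. Rh2(OAc)4 (1 mol%, CH2Cl2, rt) converts 10 through the rhodium carbene and a 1,2-alkyl shift (the established ring enlargement of cycloalkanone-derived β-hydroxy-α-diazo esters) into the ring-expanded β-keto ester (enol form) F5. Tf2O and iPr2NEt in CH2Cl2 at −78 °C give the enol triflate F6. Palladium-catalysed reduction (Pd(OAc)2 5 mol%, PPh3, Et3SiH, DMF, rt, kept mild to spare the allylic acetate) removes the triflate and gives 13.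

**Further compounds**
F1 | step 3 | (2S,3S,4R)-4-{[(2R)-2-methylbutanoyl]oxy}-2,3-bis(propanoyloxy)cyclopentan-1-one | CCC(=O)O[C@@H]1[C@H](OC(=O)CC)C(=O)C[C@H]1OC(=O)[C@H](C)CC
F2 | step 3 | (2S,3R,4R)-2-hydroxy-4-{[(2R)-2-methylbutanoyl]oxy}-3-(propanoyloxy)cyclopentan-1-one | CCC(=O)O[C@@H]1[C@H](O)C(=O)C[C@H]1OC(=O)[C@H](C)CC
F3 | step 5 | methyl 2-diazo-2-(trimethylsilyl)acetate | COC(=O)C(=[N+]=[N-])[Si](C)(C)C
F4 | step 5 | methyl 2-[(1S,2S,3S,4R)-2-acetoxy-4-{[(2R)-2-methylbutanoyl]oxy}-3-(propanoyloxy)-1-[(trimethylsilyl)oxy]cyclopentyl]-2-diazoacetate | CCC(=O)O[C@@H]1[C@H](OC(C)=O)[C@@](O[Si](C)(C)C)(C(=[N+]=[N-])C(=O)OC)C[C@H]1OC(=O)[C@H](C)CC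
F5 | step 6 | methyl (3S,4S,5R)-3-acetoxy-2-hydroxy-5-{[(2R)-2-methylbutanoyl]oxy}-4-(propanoyloxy)cyclohex-1-ene-1-carboxylate (enol form of the 2-oxo ester) | CCC(=O)O[C@@H]1[C@H](OC(C)=O)C(O)=C(C(=O)OC)C[C@H]1OC(=O)[C@H](C)CC
F6 | step 6 | methyl (3S,4S,5R)-3-acetoxy-5-{[(2R)-2-methylbutanoyl]oxy}-4-(propanoyloxy)-2-{[(trifluoromethyl)sulfonyl]oxy}cyclohex-1-ene-1-carboxylate | CCC(=O)O[C@@H]1[C@H](OC(C)=O)C(OS(=O)(=O)C(F)(F)F)=C(C(=O)OC)C[C@H]1OC(=O)[C@H](C)CC
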